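**Plan**

- Atom labels (C5, C7 …) give the position of the atom in the target SMILES. Ring A is the bromodimethylcyclohexane; the core is the cyclopentane/cyclohexane/lactone tricycle.
- Retrosynthesis: remove the acetate, cut C5–C6 (core iodide + ring A bromoketone), then in the core cut O13–C14, C18–Br and C14–CH3, restore oxygen at C8 and C16, and last cut C7–C20. This leads to an achiral 4,4-disubstituted cyclohexa-2,5-dienone made from tert-butyl benzoate.
- Feature used: in the cyclohexane ring C10–C18–C17–C16–C14–C20, quaternary C10 is flanked by C18 and C20. With the carbonyl at C16 these are enantiotopic β-carbons of a dienone, so bonding C7 to C20 closes the cyclopentane C7–C8–C9–C10–C20 and desymmetrises C10.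
- Forward order: six-membered ring (as dienone), cyclopentane by Michael closure, lactone by oxylactonisation onto C14, C18–Br, removal of the C16 and C8 oxygens, C7, then ring A joined through C6.
- Stereochemistry: C10/C20 from the catalyst; C14 by delivery of O13 from the C11 acid; C18 by reversible HBr addition (equatorial); C7 by hydrogenation from the convex face; C23 from the resolved ketone; C5 by equatorial addition to that ketone.

Key step: step 4

Remark on the chemistry: the sense of induction of the cinchona amine–thiourea cannot be fixed on paper; the quinine-derived catalyst is written, and its quinidine-derived pseudoenantiomer would be used if the other enone arm reacts.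

**Route**

Step 1
Reactants: 1 tert-butyl benzoate; 2 methyl (E)-4-bromo-3-methoxybut-2-enoate
Product: 4 tert-butyl 1-[(E)-2,4-dimethoxy-4-oxobut-2-en-1-yl]cyclohexa-2,5-diene-1-carboxylate, via Birch lithium dienolate 3 (not isolated)
Conditions: Li, NH3(l)/THF, t-BuOH (1 equiv), −78 °C; isoprene; then 2, −78 °C → rt
Reagents that add atoms: none
Why: Birch reductive alkylation, in which the ester dienolate formed by reduction of the benzoate is alkylated at the ipso carbon (future C10) by the allylic-type bromide, with no stereocentre formed.

Step 2
Reactants: 4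
Product: 5 tert-butyl 1-[(E)-2,4-dimethoxy-4-oxobut-2-en-1-yl]-4-oxocyclohexa-2,5-diene-1-carboxylate
Conditions: Rh2(cap)4 (cap = caprolactamate, 1 mol %), t-BuOOH (70% aq), K2CO3, CH2Cl2, rt
Reagents that add atoms: tert-butyl hydroperoxide, CC(C)(C)OO
Why: Catalytic allylic oxidation of the doubly allylic CH2, the usual way from a 3,3-disubstituted cyclohexa-1,4-diene to the 4,4-disubstituted cyclohexa-2,5-dienone.

Step 3
Reactants: 5
Product: 6 tert-butyl 1-(4-methoxy-2,4-dioxobutyl)-4-oxocyclohexa-2,5-diene-1-carboxylate
Conditions: 1 M HCl, THF, 0 °C → rt; used directly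
Reagents that add atoms: water, O
Why: Acid hydrolysis of the β-methoxy enoate (a masked acetoacetate) unveils the β-keto ester under conditions too mild for dienone–phenol rearrangement or loss of the tert-butyl ester.

Step 4
Reactants: 6
Product: 7 cis-fused bicyclic diketo diester (3a-tert-butyl 1-methyl cis-2,6-dioxo-1,2,3,6,7,7a-hexahydro-3aH-indene-1,3a-dicarboxylate; C10 and C20 as in the target; C7 drawn with the ester anti to C14)
Conditions: 1-[3,5-bis(trifluoromethyl)phenyl]-3-(9-deoxy-epi-quinin-9-yl)thiourea (10 mol %), toluene, −20 °C
Reagents that add atoms: none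
Why: The quinuclidine nitrogen deprotonates the β-keto ester while the thiourea hydrogen-bonds the dienone carbonyl, and C7 adds to C20, one of the two enantiotopic β-carbons, in an intramolecular Michael addition. The closest known reaction type is the amine–thiourea-catalysed desymmetrising intramolecular Michael addition of tethered nucleophiles to 4,4-disubstituted cyclohexa-2,5-dienones. The cyclopentane C7–C8–C9–C10–C20 closes in the 5-exo-trig mode. C10 and C20 are set together by the catalyst's choice between the C18 and C20 arms, and the cis ring fusion follows from the three-atom tether, which reaches C20 only on the face of C10 that carries C9; C7 is an epimerisable β-keto ester centre and is erased in step 5. The step needs enantiotopic-group selectivity, which is the catalyst's task, and a single addition, which the substrate secures because the one tether is consumed and the remaining enone has no nucleophile within reach.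

Step 5
Reactants: 7
Product: 8 enol triflate of 7 (C8–OSO2CF3, C7=C8)
Conditions: NaH, THF, 0 °C; PhNTf2, 0 °C → rt
Reagents that add atoms: N-phenylbis(trifluoromethanesulfonimide), O=S(=O)(N(c1ccccc1)S(=O)(=O)C(F)(F)F)C(F)(F)F
Why: The β-keto ester is the most acidic site, so its enolate is O-sulfonylated (enol triflate formation), which makes C7 planar and prepares C8 for deoxygenation.

Step 6
Reactants: 8
Product: 9 cyclopentene ester (3a-tert-butyl 1-methyl cis-6-oxo-3,6,7,7a-tetrahydro-3aH-indene-1,3a-dicarboxylate)
Conditions: Pd(OAc)2 (5 mol %), PPh3 (10 mol %), HCO2H, Et3N, DMF, 60 °C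
Reagents that add atoms: none
Why: Palladium-catalysed formate reduction of the vinyl triflate replaces C8–O by C8–H and leaves the conjugated cyclopentene ester, the cyclohexenone being inert to these conditions.

Step 7
Reactants: 9
Product: 10 C14-methyl enone (7-methyl derivative of 9, both C14 epimers)
Conditions: LiN(iPr)2, THF, −78 °C; MeI, DMPU, −78 → −30 °C
Reagents that add atoms: iodomethane, CI
Why: Kinetic α′-deprotonation of the cyclohexenone (C14 is its only enolisable position, since C10 is quaternary) followed by enolate C-methylation; the C14 configuration does not matter because C14 is enolised again in step 8.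

Step 8
Reactants: 10
Product: 12 tricyclic enone lactone (O13–C14 bond formed; C14 methyl exo; enone C16(=O)–C17=C18; methyl ester on C7=C8), via keto acid 11 (not isolated)
Conditions: CF3CO2H, CH2Cl2, 0 °C → rt; evaporate; PhI(OH)OTs, CH2Cl2, 40 °C
Reagents that add atoms: none
Why: Acidolysis frees the C11 acid and the trivalent-iodine reagent then effects oxylactonisation of the 5-oxo acid through the C14 enol; the carboxylate can reach C14 only on the face of C10 that carries C11, which fixes C14.

Step 9
Reactants: 12
Product: 13 β-bromo ketone lactone (C18–Br equatorial, cis to C11)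
Conditions: HBr (33% in AcOH), CH2Cl2, 0 °C; cold NaHCO3 wash; used crude
Reagents that add atoms: hydrogen bromide, Br
Why: Conjugate addition of HBr to the cyclohexenone is reversible, so bromide should settle under thermodynamic control in the equatorial position at C18, away from the syn-axial C7 on C20.

Step 10
Reactants: 13
Product: 15 bromo lactone ester with C16 as CH2, via tosylhydrazone 14 (not isolated)
Conditions: TsNHNH2, AcOH (cat.), THF, rt; then catecholborane, CHCl3, 0 °C; NaOAc·3H2O, 60 °C
Reagents that add atoms: none
Why: Caglioti-type deoxygenation, in which the tosylhydrazone is reduced by the borane and the resulting diazene loses N2, under weakly acidic to neutral conditions that should spare the secondary bromide, the lactone and the unsaturated ester.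

Step 11
Reactants: 15
Product: 16 bromo lactone cyclopentenecarboxylic acid
Conditions: LiOH, THF/H2O, rt; then 1 M HCl to pH 2
Reagents that add atoms: lithium hydroxide, [Li+].[OH-]
Why: Saponification of the methyl ester while C7 is still sp2, so nothing can epimerise; a lactone opened by hydroxide recloses on acidification because the acid and the tertiary alcohol are held cis-1,3.

Step 12
Reactants: 16
Product: 17 saturated acid (C7–H cis to C20–H; carboxyl on the concave face, cis to C14)
Conditions: H2 (1 atm), PtO2, EtOAc, rt
Reagents that add atoms: none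
Why: Heterogeneous hydrogenation should deliver H2 to the cyclopentene face anti to the six-membered ring (the convex face), which sets C7 as in the target; PtO2 without base leaves the alkyl bromide alone.

Step 13
Reactants: 17
Product: 18 primary alcohol (C6H2OH)
Conditions: BH3·THF, THF, 0 °C → rt; MeOH
Reagents that add atoms: none
Why: Borane reduces the carboxylic acid chemoselectively in the presence of the lactone and the bromide and does not touch C7.

Step 14
Reactants: 18
Product: 19 primary iodide (C6H2I)
Conditions: I2, PPh3, imidazole, CH2Cl2, 0 °C → rt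
Reagents that add atoms: iodine, II
Why: Appel-type iodination of the primary alcohol by SN2 at CH2.

Step 15
Reactants: 20 6-methylhept-5-en-2-one
Product: 21 diethyl 6-methylhepta-1,5-dien-2-yl phosphate
Conditions: LiN(iPr)2, THF, −78 °C; ClP(O)(OEt)2, −78 °C → rt
Reagents that add atoms: diethyl chlorophosphate, CCOP(=O)(Cl)OCC
Why: Kinetic deprotonation at the methyl group and O-phosphorylation give the terminal enol phosphate, a nucleophile weak enough to leave the electrophile of step 16 to the trisubstituted alkene.

Step 16
Reactants: 21
Product: 22 rac-4-(chloromercurio)-3,3-dimethylcyclohexanone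
Conditions: Hg(O2CCF3)2, MeNO2, 0 °C; then aq NaCl
Reagents that add atoms: mercuric trifluoroacetate, FC(F)(F)C(=O)O[Hg]OC(=O)C(F)(F)F; sodium chloride, [Na+].[Cl-]
Why: Mercuric-ion-initiated cation–olefin cyclisation, in which the mercurinium ion is opened at its tertiary carbon by the enol phosphate carbon through a six-membered chair and hydrolysis gives the ketone (racemic).

Step 17
Reactants: 22
Product: 23 rac-4-bromo-3,3-dimethylcyclohexanone
Conditions: Br2, LiBr, pyridine, O2, 0 °C, dark
Reagents that add atoms: bromine, BrBr
Why: Brominative demercuration puts bromine next to the quaternary carbon, a position closed to SN2; with one stereocentre the product is racemic whatever the mechanism.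

Step 18
Reactants: 23; 24 (R,R)-hydrobenzoin
Product: 25 (R,R)-hydrobenzoin ketal of (R)-4-bromo-3,3-dimethylcyclohexanone
Conditions: TsOH·H2O (cat.), benzene, reflux with azeotropic removal of water; chromatographic separation of the two diastereomers
Reagents that add atoms: none
Why: Ketalisation with a C2-symmetric diol creates no new stereocentre, so exactly two diastereomers form (classical resolution through diastereomeric ketals); the one from the (R)-ketone is kept, with assignment by X-ray using the bromine atom.

Step 19
Reactants: 25
Product: 26 (R)-4-bromo-3,3-dimethylcyclohexanone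
Conditions: 2 M HCl, THF, 50 °C
Reagents that add atoms: water, O
Why: Acid-catalysed ketal hydrolysis releases the enantiopure ketone, whose C–Br centre is γ to the carbonyl and cannot epimerise.

Step 20
Reactants: 19; 26
Product: 27 tertiary alcohol (deacetyl target; C5–OH axial, cis to C23–Br)
Conditions: 26 (1.5 equiv), SmI2 (2.2 equiv), NiI2 (2 mol %), THF, 0 °C → rt; chromatography
Reagents that add atoms: none
Why: Samarium Barbier reaction, in which SmI2 reduces the primary iodide faster than the secondary bromides and the alkylsamarium adds to the ketone from the equatorial side, anti to the axial C25 methyl; this gives the axial C5 alkoxide, cis to bromine when the ketone reacts through its bromine-equatorial chair, and the C5 epimer from the other chair would be removed by chromatography.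

Step 21
Reactants: 27
Product: 28 target acetate CNP0133010.1
Conditions: Ac2O, Sc(OTf)3 (2 mol %), MeCN, −20 °C
Reagents that add atoms: acetic anhydride, CC(=O)OC(C)=O
Why: Lewis-acid-catalysed acetylation of the hindered tertiary alcohol at low temperature, an O-acylation that leaves the C5–O bond and its configuration untouched.

**Compound list**

1 | tert-butyl benzoate | CC(C)(C)OC(=O)c1ccccc1 | starting material
2 | methyl (E)-4-bromo-3-methoxybut-2-enoate | COC(=O)/C=C(/OC)CBr | starting material
3 | Birch lithium dienolate (lithium enolate of tert-butyl cyclohexa-2,5-diene-1-carboxylate) | [Li+].CC(C)(C)OC([O-])=C1C=CCC=C1 | intermediate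
4 | tert-butyl 1-[(E)-2,4-dimethoxy-4-oxobut-2-en-1-yl]cyclohexa-2,5-diene-1-carboxylate | COC(=O)/C=C(/OC)CC1(C(=O)OC(C)(C)C)C=CCC=C1 | intermediate
5 | tert-butyl 1-[(E)-2,4-dimethoxy-4-oxobut-2-en-1-yl]-4-oxocyclohexa-2,5-diene-1-carboxylate | COC(=O)/C=C(/OC)CC1(C(=O)OC(C)(C)C)C=CC(=O)C=C1 | intermediate
6 | tert-butyl 1-(4-methoxy-2,4-dioxobutyl)-4-oxocyclohexa-2,5-diene-1-carboxylate | COC(=O)CC(=O)CC1(C(=O)OC(C)(C)C)C=CC(=O)C=C1 | intermediate
7 | cis-fused bicyclic diketo diester, 3a-tert-butyl 1-methyl cis-2,6-dioxo-1,2,3,6,7,7a-hexahydro-3aH-indene-1,3a-dicarboxylate (C7 epimerisable, ester drawn anti to C14) | COC(=O)[C@@H]1C(=O)C[C@@]2(C(=O)OC(C)(C)C)C=CC(=O)C[C@@H]12 | intermediate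
8 | enol triflate of 7 (C8–OSO2CF3, C7=C8) | COC(=O)C1=C(OS(=O)(=O)C(F)(F)F)C[C@@]2(C(=O)OC(C)(C)C)C=CC(=O)C[C@@H]12 | intermediate
9 | 3a-tert-butyl 1-methyl cis-6-oxo-3,6,7,7a-tetrahydro-3aH-indene-1,3a-dicarboxylate | COC(=O)C1=CC[C@@]2(C(=O)OC(C)(C)C)C=CC(=O)C[C@@H]12 | intermediate
10 | 7-methyl derivative of 9 (C14 methyl, both epimers) | COC(=O)C1=CC[C@@]2(C(=O)OC(C)(C)C)C=CC(=O)C(C)[C@@H]12 | intermediate
11 | keto acid, cis-1-(methoxycarbonyl)-7-methyl-6-oxo-3,6,7,7a-tetrahydro-3aH-indene-3a-carboxylic acid | COC(=O)C1=CC[C@@]2(C(=O)O)C=CC(=O)C(C)[C@@H]12 | intermediate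
12 | tricyclic enone lactone (lactone C11(=O)–O13–C14; C14 methyl exo; C16 ketone; C17=C18; methyl ester on C7=C8) | COC(=O)C1=CC[C@@]23C(=O)O[C@@](C)(C(=O)C=C2)[C@@H]13 | intermediate
13 | β-bromo ketone lactone (C18–Br equatorial, cis to C11) | COC(=O)C1=CC[C@@]23C(=O)O[C@@](C)(C(=O)C[C@H]2Br)[C@@H]13 | intermediate
14 | C16 tosylhydrazone of 13 | COC(=O)C1=CC[C@@]23C(=O)O[C@@](C)(C(=NNS(=O)(=O)c4ccc(C)cc4)C[C@H]2Br)[C@@H]13 | intermediate
15 | bromo lactone methyl ester (C16 = CH2; C7=C8) | COC(=O)C1=CC[C@@]23C(=O)O[C@@](C)(CC[C@H]2Br)[C@@H]13 | intermediate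
16 | bromo lactone cyclopentenecarboxylic acid | OC(=O)C1=CC[C@@]23C(=O)O[C@@](C)(CC[C@H]2Br)[C@@H]13 | intermediate
17 | saturated bromo lactone acid (C7–H cis to C20–H) | OC(=O)[C@H]1CC[C@@]23C(=O)O[C@@](C)(CC[C@H]2Br)[C@@H]13 | intermediate
18 | bromo lactone primary alcohol (C6H2OH) | OC[C@H]1CC[C@@]23C(=O)O[C@@](C)(CC[C@H]2Br)[C@@H]13 | intermediate
19 | bromo lactone primary iodide (C6H2I) | IC[C@H]1CC[C@@]23C(=O)O[C@@](C)(CC[C@H]2Br)[C@@H]13 | intermediate
20 | 6-methylhept-5-en-2-one | CC(=O)CCC=C(C)C | starting material
21 | diethyl 6-methylhepta-1,5-dien-2-yl phosphate | C=C(CCC=C(C)C)OP(=O)(OCC)OCC | intermediate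
22 | rac-4-(chloromercurio)-3,3-dimethylcyclohexanone | O=C1CCC([Hg]Cl)C(C)(C)C1 | intermediate
23 | rac-4-bromo-3,3-dimethylcyclohexanone | O=C1CCC(Br)C(C)(C)C1 | intermediate
24 | (R,R)-hydrobenzoin | O[C@H](c1ccccc1)[C@H](O)c1ccccc1 | starting material
25 | (R,R)-hydrobenzoin ketal of (R)-4-bromo-3,3-dimethylcyclohexanone | C12(CC[C@@H](Br)C(C)(C)C1)O[C@H](c1ccccc1)[C@@H](c1ccccc1)O2 | intermediate
26 | (R)-4-bromo-3,3-dimethylcyclohexanone | O=C1CC[C@@H](Br)C(C)(C)C1 | intermediate
27 | tertiary alcohol, deacetyl target | O[C@@]1(C[C@H]2CC[C@@]34C(=O)O[C@@](C)(CC[C@H]3Br)[C@@H]24)CC[C@@H](Br)C(C)(C)C1 | intermediate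
28 | CNP0133010.1 | CC(=O)O[C@@]1(C[C@H]2CC[C@@]34C(=O)O[C@@](C)(CC[C@H]3Br)[C@@H]24)CC[C@@H](Br)C(C)(C)C1 | target

**Count and risks**

Total steps: 21. Longest linear sequence: 16 (steps 1–14, 20, 21).

1. Step 20. What may go wrong: poor control of C5 relative to C23, because 4-halocyclohexanones tend to populate the chair with axial halogen and equatorial attack on that chair gives the C5 epimer; in addition a secondary bromide may be reduced by SmI2. Fallback, from 19 and 26, returning at 27: 19 is heated with PPh3 in MeCN to give the phosphonium iodide F1. Its ylide (NaN(SiMe3)2, THF, −78 → 0 °C) undergoes a Wittig reaction with 26 to give the alkylidenecyclohexane F2 (E/Z mixture, of no consequence). Mukaiyama hydration (Mn(dpm)3, dpm = dipivaloylmethanate, PhSiH3, O2, i-PrOH, 0 °C) then puts hydrogen on C6 and oxygen on the tertiary C5 radical, giving 27. Here oxygen rather than carbon enters anti to the axial methyl, so for a given chair this sequence gives the opposite C5 configuration to step 20, and the two sequences together cover both chairs.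

2. Step 10. What may go wrong: loss of HBr by retro-conjugate addition while the hydrazone forms or during the acetate-induced breakdown, giving unsaturated or debrominated material. Fallback, from 13, returning at 15: 13 is converted with ethane-1,2-dithiol and BF3·OEt2 (CH2Cl2, 0 °C, acidic throughout) into the dithiolane F3, which is desulfurised with sponge nickel (Ni, deactivated by refluxing in acetone; EtOH, rt) to give 15, the deactivated metal being chosen to spare the C–Br bond and the conjugated alkene.

3. Step 8. What may go wrong: no reaction or unselective oxidation, because the trivalent-iodine reagent must functionalise a hindered, fully substituted α-carbon. Fallback, from 11 (isolated after the acidolysis), returning at 12: 11 is brominated at C14 with CuBr2 (EtOAc–CHCl3, reflux) to give the α′-bromo keto acid F4; Ag2CO3 in MeCN then closes the lactone by intramolecular carboxylate displacement, which is possible only on the C11 face, to give 12.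

**Further compounds**

F1 | step 20 | phosphonium iodide from 19 (C6H2–PPh3 iodide) | [I-].c1ccc(cc1)[P+](c1ccccc1)(c1ccccc1)C[C@H]1CC[C@@]23C(=O)O[C@@](C)(CC[C@H]2Br)[C@@H]13
F2 | step 20 | alkylidenecyclohexane (C5=C6, E/Z mixture) | Br[C@@H]1CCC(=C[C@H]2CC[C@@]34C(=O)O[C@@](C)(CC[C@H]3Br)[C@@H]24)CC1(C)C
F3 | step 10 | C16 1,3-dithiolane of 13 | COC(=O)C1=CC[C@@]23C(=O)O[C@@](C)(C4(SCCS4)C[C@H]2Br)[C@@H]13
F4 | step 8 | α′-bromo keto acid (C14–Br, either epimer) | COC(=O)C1=CC[C@@]2(C(=O)O)C=CC(=O)C(C)(Br)[C@@H]12
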